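**Plan**

Numbering: C1 = lactone C=O, C2 = CH2, C3 = ring-fusion CH (ether O), C4 = ring-fusion C (CH3, lactone O), C5 = CH2, C6 = ether C (CH3, chain), C7–C18 = chain, then phenyl. Ring A = γ-lactone, ring B = tetrahydrofuran.
Retrosynthetic cuts: (a) C8–C9 is desaturated to an E-alkene. (b) The O–C3 bond of ring B is opened (retro-oxa-Michael) to a C2=C3 butenolide with a tertiary carbinol at C6. (c) The C6–C7 bond is cut to a C1–C6 methyl ketone and an α-chiral allylboron reagent C7–C18. (d) Cutting C2=C3 (Wittig) and C5–C6 (epoxide opening) reduces the ketone to 2-methylglycidol.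
Enabling feature: the ether oxygen of ring B is bound to C3, which is β to the lactone carbonyl C1, and to C6, a carbinol carbon bearing CH3 and two CH2 groups. Ring B is therefore a latent methyl ketone plus butenolide, so an allyl donor attacking through its CH2 terminus makes C6–C7 and frees the oxygen that closes ring B.
Forward order: ring A (steps 1–4), chain reagent (steps 5–7), C6–C7 union and closure of ring B in one operation (step 8), chain saturation (step 9).
Stereochemistry: C4 is bought with (R)-2-methylglycidol. C6 comes from the C9–B stereocentre (set with (−)-sparteine) by chirality transfer through a chair transition state that destroys C9. C3 follows from C4 through the obligatory cis ring fusion.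

Key step: step 8

Assumption: (R)-2-methylglycidol, 10-bromodecan-1-ol, (−)-sparteine, vinylboronic acid pinacol ester and (triphenylphosphoranylidene)ketene are taken as commercial.

**Step 1**
Reactants: 1 (R)-(2-methyloxiran-2-yl)methanol ((R)-2-methylglycidol)
Product: 2 (S)-2,4-dimethylpent-4-ene-1,2-diol
Conditions: CH2=C(CH3)MgBr (3 equiv), CuI (10 mol %), THF, −30 to 0 °C
Reagents that add atoms: isopropenylmagnesium bromide, C=C(C)[Mg]Br
Why: Copper-catalysed Grignard opening of a 2,2-disubstituted epoxide is an SN2 attack at the unsubstituted CH2 terminus (C5), so the C4–O bond and the purchased stereocentre are untouched, and the possible Payne rearrangement of the alkoxide is degenerate and cannot erode it.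

**Step 2**
Reactants: 2 (S)-2,4-dimethylpent-4-ene-1,2-diol
Product: 3 (S)-2-hydroxy-2,4-dimethylpent-4-enal
Conditions: SO3·pyridine, DMSO, Et3N, CH2Cl2, 0 °C
Reagents that add atoms: none
Why: Parikh–Doering oxidation takes the primary alcohol to the aldehyde under mild conditions, while the tertiary C4 hydroxyl cannot be oxidised and C4, which bears no hydrogen, cannot epimerise.

**Step 3**
Reactants: 3 (S)-2-hydroxy-2,4-dimethylpent-4-enal
Product: 5 (S)-5-methyl-5-(2-methylprop-2-en-1-yl)furan-2(5H)-one, via ester ylide 4 (not isolated)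
Conditions: Ph3P=C=C=O, toluene, 90 °C
Reagents that add atoms: (triphenylphosphoranylidene)ketene (Bestmann ylide), O=C=C=P(c1ccccc1)(c1ccccc1)c1ccccc1
Why: The tertiary hydroxyl adds to the cumulated ylide to give the stabilised ester ylide 4, whose intramolecular Wittig reaction with the neighbouring aldehyde can only give the ring (Z) alkene, that is ring A as a butenolide, with C4 unaffected.

**Step 4**
Reactants: 5 (S)-5-methyl-5-(2-methylprop-2-en-1-yl)furan-2(5H)-one
Product: 7 (S)-5-methyl-5-(2-oxopropyl)furan-2(5H)-one, via ozonide 6 (not isolated)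
Conditions: O3, CH2Cl2, −78 °C (Sudan Red 7B end point); then Me2S, −78 °C to rt
Reagents that add atoms: ozone, [O-][O+]=O
Why: Ozonolysis is electrophilic and should consume the electron-rich 1,1-disubstituted alkene well before the electron-poor butenolide alkene when ozone is titrated against a dye, and the neutral reductive work-up spares the base-sensitive β-acyloxy ketone.

**Step 5**
Reactants: 8 10-bromodecan-1-ol
Product: 9 10-phenyldecan-1-ol
Conditions: PhMgBr (2.5 equiv), Li2CuCl4 (3 mol %), THF, 0 °C to rt
Reagents that add atoms: phenylmagnesium bromide, Br[Mg]c1ccccc1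
Why: Copper-catalysed cross-coupling of a Grignard reagent with a primary alkyl bromide (Kochi coupling) tolerates the alkoxide that the first equivalent of Grignard reagent makes from the free alcohol.

**Step 6**
Reactants: 9 10-phenyldecan-1-ol
Product: 10 10-phenyldecyl N,N-diisopropylcarbamate
Conditions: iPr2NC(O)Cl, Et3N, CH2Cl2, reflux
Reagents that add atoms: N,N-diisopropylcarbamoyl chloride, CC(C)N(C(C)C)C(=O)Cl
Why: O-Carbamoylation of a primary alcohol installs the group that directs the lithiation and later leaves in the lithiation–borylation.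

**Step 7**
Reactants: 10 10-phenyldecyl N,N-diisopropylcarbamate
Product: 13 (R)-4,4,5,5-tetramethyl-2-(12-phenyldodec-1-en-3-yl)-1,3,2-dioxaborolane, via lithiated carbamate 11 (not isolated), via vinyl boronate complex 12 (not isolated)
Conditions: sBuLi, (−)-sparteine, Et2O, −78 °C; vinyl-Bpin, −78 °C; MgBr2·OEt2, −78 °C to reflux
Reagents that add atoms: vinylboronic acid pinacol ester, C=CB1OC(C)(C)C(C)(C)O1
Why: In this lithiation–borylation, sBuLi/(−)-sparteine removes the pro-S proton next to the carbamate oxygen to give configurationally stable 11, borylation with retention gives 12, and the vinyl group then migrates from boron to carbon anti to the departing carbamate (stereospecific 1,2-metallate rearrangement), which sets C9 as R.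

**Step 8**
Reactants: 13 (R)-4,4,5,5-tetramethyl-2-(12-phenyldodec-1-en-3-yl)-1,3,2-dioxaborolane; 7 (S)-5-methyl-5-(2-oxopropyl)furan-2(5H)-one
Product: 18 (3aS,5S,6aS)-5,6a-dimethyl-5-[(2E)-12-phenyldodec-2-en-1-yl]tetrahydrofuro[3,2-b]furan-2(3H)-one, via butyl boronate complex 14 (not isolated), via borinic ester 15 (not isolated), via butylboronate ester 16 (not isolated), via hydroxybutenolide 17 (not isolated)
Conditions: 13, nBuLi, THF, −78 °C; (CF3CO)2O, −78 °C; 7, −78 to −20 °C; pH 7 buffer; then DBU (20 mol %), CH2Cl2, rt
Reagents that add atoms: none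
Why: nBuLi adds to the boron of 13 and trifluoroacetic anhydride then acylates one pinacol oxygen, so the sluggish boronic ester becomes the strongly Lewis-acidic borinic ester 15, which binds the ketone oxygen of 7 and passes on its allyl group through a closed six-membered chair (B, O, C6, C7, C8, C9) in which the unsubstituted terminus C7 bonds to C6 while the C9–B bond breaks and C8=C9 forms. The closest known reaction types are the enantiospecific allylboration of aldehydes and ketones with α-substituted allyl borinic esters generated in this way and the base-catalysed intramolecular oxa-Michael addition of hydroxyalkyl butenolides. C6 is controlled by the R stereocentre at C9, which is consumed in the act: with the (CH2)9Ph group equatorial on C9 (hence the E alkene), the neopentyl-like C5 arm of the ketone equatorial and the methyl group axial, the allyl unit reaches only the Si face of the carbonyl group and C6 forms as S. After hydrolysis of 16, catalytic DBU lets the C6 hydroxyl of 17 add to C3 in a 5-exo-trig closure of ring B (O, C6, C5, C4, C3), and C3 is controlled by C4, since the short tether through C5 can deliver the oxygen only to the butenolide face that carries C5, which gives the cis-fused 2,6-dioxabicyclo[3.3.0]octanone in which the reversible addition collects. The step needs chemoselectivity for the ketone over the lactone carbonyl and the enoate carbon C3, secured because allylboron reagents transfer allyl only to a coordinated ketone or aldehyde carbonyl, and it needs the absence of base until the ketone is consumed, because 7 is a β-acyloxy ketone that would eliminate the lactone carboxylate. It also needs a clean preference for the one chair, which the small ligands on boron in 15 (butyl and one alkoxide) and the size difference between CH3 and the C5 arm bearing the fully substituted C4 are expected to secure.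

**Step 9**
Reactants: 18 (3aS,5S,6aS)-5,6a-dimethyl-5-[(2E)-12-phenyldodec-2-en-1-yl]tetrahydrofuro[3,2-b]furan-2(3H)-one
Product: 19 plakortone L, (3aS,5S,6aS)-5,6a-dimethyl-5-(12-phenyldodecyl)tetrahydrofuro[3,2-b]furan-2(3H)-one
Conditions: H2 (1 atm), Pd/C, EtOAc, rt
Reagents that add atoms: none
Why: Heterogeneous catalytic hydrogenation saturates the only C=C bond, the last trace of the allyl helper, while the lactone, the ether, the phenyl ring and the three stereocentres are inert under one atmosphere of hydrogen.

**Compound list**

1 | (R)-(2-methyloxiran-2-yl)methanol | C[C@@]1(CO)CO1 | starting material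
2 | (S)-2,4-dimethylpent-4-ene-1,2-diol | CC(=C)C[C@](C)(O)CO | intermediate
3 | (S)-2-hydroxy-2,4-dimethylpent-4-enal | CC(=C)C[C@](C)(O)C=O | intermediate
4 | (S)-2,4-dimethyl-1-oxopent-4-en-2-yl (triphenylphosphoranylidene)acetate | CC(=C)C[C@@](C)(C=O)OC(=O)C=P(c1ccccc1)(c1ccccc1)c1ccccc1 | intermediate
5 | (S)-5-methyl-5-(2-methylprop-2-en-1-yl)furan-2(5H)-one | CC(=C)C[C@]1(C)OC(=O)C=C1 | intermediate
6 | (5S)-5-methyl-5-[(3-methyl-1,2,4-trioxolan-3-yl)methyl]furan-2(5H)-one (both configurations at the trioxolane carbon) | CC1(C[C@]2(C)OC(=O)C=C2)OCOO1 | intermediate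
7 | (S)-5-methyl-5-(2-oxopropyl)furan-2(5H)-one | CC(=O)C[C@]1(C)OC(=O)C=C1 | intermediate
8 | 10-bromodecan-1-ol | OCCCCCCCCCCBr | starting material
9 | 10-phenyldecan-1-ol | OCCCCCCCCCCc1ccccc1 | intermediate
10 | 10-phenyldecyl N,N-diisopropylcarbamate | CC(C)N(C(C)C)C(=O)OCCCCCCCCCCc1ccccc1 | intermediate
11 | (S)-1-lithio-10-phenyldecyl N,N-diisopropylcarbamate (as its (−)-sparteine complex) | [Li][C@@H](CCCCCCCCCc1ccccc1)OC(=O)N(C(C)C)C(C)C | intermediate
12 | lithium (S)-[1-(diisopropylcarbamoyloxy)-10-phenyldecyl](vinyl)(pinacolato)borate | [Li+].C=C[B-]1(OC(C)(C)C(C)(C)O1)[C@@H](CCCCCCCCCc1ccccc1)OC(=O)N(C(C)C)C(C)C | intermediate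
13 | (R)-4,4,5,5-tetramethyl-2-(12-phenyldodec-1-en-3-yl)-1,3,2-dioxaborolane | C=C[C@@H](CCCCCCCCCc1ccccc1)B1OC(C)(C)C(C)(C)O1 | intermediate
14 | lithium (R)-butyl(12-phenyldodec-1-en-3-yl)(pinacolato)borate | [Li+].C=C[C@@H](CCCCCCCCCc1ccccc1)[B-]1(CCCC)OC(C)(C)C(C)(C)O1 | intermediate
15 | 2,3-dimethyl-3-(trifluoroacetoxy)butan-2-yl (R)-butyl(12-phenyldodec-1-en-3-yl)borinate | C=C[C@@H](CCCCCCCCCc1ccccc1)B(CCCC)OC(C)(C)C(C)(C)OC(=O)C(F)(F)F | intermediate
16 | mixed butylboronate of tertiary alcohol 17 and pinacol monotrifluoroacetate | C[C@](OB(CCCC)OC(C)(C)C(C)(C)OC(=O)C(F)(F)F)(C/C=C/CCCCCCCCCc1ccccc1)C[C@]1(C)OC(=O)C=C1 | intermediate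
17 | (S)-5-[(2S,4E)-2-hydroxy-2-methyl-14-phenyltetradec-4-en-1-yl]-5-methylfuran-2(5H)-one | C[C@](O)(C/C=C/CCCCCCCCCc1ccccc1)C[C@]1(C)OC(=O)C=C1 | intermediate
18 | (3aS,5S,6aS)-5,6a-dimethyl-5-[(2E)-12-phenyldodec-2-en-1-yl]tetrahydrofuro[3,2-b]furan-2(3H)-one | C[C@]1(C/C=C/CCCCCCCCCc2ccccc2)C[C@]2(C)OC(=O)C[C@@H]2O1 | intermediate
19 | plakortone L, (3aS,5S,6aS)-5,6a-dimethyl-5-(12-phenyldodecyl)tetrahydrofuro[3,2-b]furan-2(3H)-one | C[C@]1(CCCCCCCCCCCCc2ccccc2)C[C@]2(C)OC(=O)C[C@@H]2O1 | target

**Step count**

Total step count: 9.
Longest linear sequence: 6 steps (1, 2, 3, 4, 8, 9).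

**Steps most likely to fail**

**Step 8.** The facial fidelity at the ketone may be lost. The chair may not distinguish the methyl group from the C5 arm sharply enough, or part of the reaction may run through the chair with the C9 substituent axial. Either channel erodes the configuration at C6.
The fallback sets out from 7 and 9 and returns at 18. It hands stereocontrol to a chiral catalyst acting on the smallest allyl donor and moves the union of the large pieces to an olefin metathesis.
- Ketone 7 is allylated with allyldiisopropoxyborane under catalysis by enantiopure 3,3'-dibromo-BINOL (the antipode that directs allyl to the Si face; toluene/PhCF3, −35 °C). This gives (S)-5-[(S)-2-hydroxy-2-methylpent-4-en-1-yl]-5-methylfuran-2(5H)-one F1.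
- Catalytic DBU closes F1 to (3aS,5S,6aS)-5-allyl-5,6a-dimethyltetrahydrofuro[3,2-b]furan-2(3H)-one F2.
- Alcohol 9 is oxidised (SO3·pyridine, DMSO, Et3N) to 10-phenyldecanal F3 and methylenated (Ph3P=CH2, THF) to 11-phenylundec-1-ene F4.
- Cross-metathesis of F2 with excess F4 (second-generation Grubbs catalyst, CH2Cl2, 40 °C) gives 18. Its alkene geometry does not matter for step 9.

**Step 3.** The hindered tertiary hydroxyl may add slowly to the cumulated ylide. That would leave time for self-condensation or α-ketol rearrangement of the hydroxy aldehyde.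
The fallback sets out from 3 and returns at 5. Aldehyde 3 undergoes an ordinary E-selective Wittig reaction with Ph3P=CHCO2Me (CH2Cl2, rt), which tolerates the free hydroxyl and gives methyl (2E,4S)-4-hydroxy-4,6-dimethylhepta-2,6-dienoate F5. Sensitised photochemical E-to-Z isomerisation of F5 is then drained by spontaneous lactonisation of the Z isomer to 5.

**Step 4.** Ozone may also attack the butenolide alkene (over-oxidation). The lactone carboxylate may also undergo β-elimination from the β-acyloxy ketone during work-up or chromatography.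
The fallback sets out from 1 and returns at 7. It releases the ketone by neutral hydration instead of oxidative cleavage.
- Epoxide 1 is opened with lithium acetylide–ethylenediamine (DMSO, rt) to (S)-2-methylpent-4-yne-1,2-diol F6.
- Parikh–Doering oxidation gives (S)-2-hydroxy-2-methylpent-4-ynal F7.
- The cumulated ylide of step 3 converts F7 into (S)-5-methyl-5-(prop-2-yn-1-yl)furan-2(5H)-one F8.
- Markovnikov hydration of the terminal alkyne (Ph3PAuNTf2, wet 1,4-dioxane, rt) gives 7, which is used crude in step 8.

**Further compounds**

F1 | step 8 | (S)-5-[(S)-2-hydroxy-2-methylpent-4-en-1-yl]-5-methylfuran-2(5H)-one | C[C@](O)(CC=C)C[C@]1(C)OC(=O)C=C1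
F2 | step 8 | (3aS,5S,6aS)-5-allyl-5,6a-dimethyltetrahydrofuro[3,2-b]furan-2(3H)-one | C[C@]1(CC=C)C[C@]2(C)OC(=O)C[C@@H]2O1
F3 | step 8 | 10-phenyldecanal | O=CCCCCCCCCCc1ccccc1
F4 | step 8 | 11-phenylundec-1-ene | C=CCCCCCCCCCc1ccccc1
F5 | step 3 | methyl (2E,4S)-4-hydroxy-4,6-dimethylhepta-2,6-dienoate | CC(=C)C[C@](C)(O)/C=C/C(=O)OC
F6 | step 4 | (S)-2-methylpent-4-yne-1,2-diol | C#CC[C@](C)(O)CO
F7 | step 4 | (S)-2-hydroxy-2-methylpent-4-ynal | C#CC[C@](C)(O)C=O
F8 | step 4 | (S)-5-methyl-5-(prop-2-yn-1-yl)furan-2(5H)-one | C#CC[C@]1(C)OC(=O)C=C1
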